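**Pitfall:** a product share that stays put over time is easily taken for a property of the molecules, when it may record how the charge was shared out.

| flask | starting material | reagent | other conformer | remark | time |
|---|---|---|---|---|---|
| ochre | 0.20 M | 0.30 M | 0.10 M | run made earlier |  |
| grey | 0.28 M | 0.30 M | 0.10 M | run made earlier |  |
| red | 0.44 M | 0.30 M | 0.10 M | run made earlier |  |
| cedar | 0.20 M | 0.300 M | 0.100 M (fed, over 3.20 d) | all but other conformer at the start; other conformer goes in evenly over 3.20 d, the run ends at 4.0 d | 4.0 d |
| ash | 0.20 M | 0.300 M | 0.100 M | everything together in a closed stirred flask, run for 4.0 d | 4.0 d |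
| birch | 0.20 M | 0.300 M | 0.100 M | one stirred flow tank at steady state, fed with the mixture as stated, mean residence time 4.0 d |  |
| oak | 0.20 M | 0.300 M (fed, over 3.20 d) | 0.100 M | all but reagent at the start; reagent goes in evenly over 3.20 d, the run ends at 4.0 d | 4.0 d |

| run | time / d | target / % | isomer of the product / % |
|---|---|---|---|
| ochre | 0.417 | 28.5 | 44.3 |
| ochre | 0.833 | 33.9 | 49.7 |
| ochre | 1.25 | 37.1 | 53.6 |
| ochre | 1.67 | 37.5 | 54.4 |
| ochre | 2.08 | 38.0 | 57.1 |
| ochre | 2.50 | 38.3 | 56.7 |
| grey | 0.167 | 20.3 | 31.9 |
| grey | 0.500 | 29.1 | 39.2 |
| grey | 0.833 | 30.4 | 43.4 |
| grey | 1.25 | 31.1 | 45.6 |
| grey | 1.67 | 31.7 | 46.3 |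
| grey | 2.50 | 32.1 | 46.8 |
| red | 0.167 | 19.5 | 25.6 |
| red | 0.500 | 22.8 | 30.9 |
| red | 0.833 | 23.6 | 31.9 |
| red | 1.25 | 23.9 | 32.5 |
| red | 1.67 | 23.6 | 31.9 |
| red | 2.50 | 23.2 | 32.3 |

(each reading ± 0.5 percentage points)

* the set-up with the highest share of target in all that became target or isomer of the product, at the outlet or at the end ("none" if the first two lie within 2 percentage points) (cedar / ash / birch / oak / none)
* share of target in all that became target or isomer of the product, at the outlet or at the end, cedar
* share of target in all that became target or isomer of the product, at the outlet or at the end, ash
* share of target in all that became target or isomer of the product, at the outlet or at the end, birch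
* share of target in all that became target or isomer of the product, at the outlet or at the end, oak

- the stated concentrations are those of everything mixed, before any reaction; amounts are the same in each set-up
- the feed brings no volume worth counting
- the earlier runs were made in a closed, stirred flask

*Which conformer feeds which product?*
Grey to red adds starting material, with reagent and other conformer held. At the first reading, 0.167 d, the amount of target grows by a factor 1.37, isomer by 1.14. I read target as coming from starting material, isomer from other conformer.

*What is the zero of your scale?*
The slow-exchange limit of the Curtin–Hammett picture: no molecule changes conformer and each reacts. Target's share is then the frozen share, the fraction of the charge that is starting material, 66.7%.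

*And ochre?*
The share in ochre reads 39.1% at the first reading and 40.3% at the last, below the frozen share. I call that gap of 26 percentage points the leak.

*Through what does it leak?*
Through the flip, as I read it: starting material can meet reagent, at a rate that follows reagent, or become other conformer, at a rate that doesn't.

*So what do you commit to?*
Ash sits at the ochre share. I expect cedar, with reagent charged at the start and other conformer dosed, between that share and the frozen share. I expect oak, with reagent dosed, and birch, with its back-mixing, below ash.

The forecast runs the opposite way, "Target share rises when reagent stays low": cedar 36%, ash 40.2%, birch 45%, oak 46%, best none.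

The flask gives cedar 51.6%, ash 39.9%, birch 29.7%, oak 21.8%; best is cedar.

    starting material ⇌ other conformer (K = 0.270, k = 0.0330 h⁻¹)
    starting material + reagent → target (k = 0.670 M⁻¹ h⁻¹)
    reagent + other conformer → isomer of the product (k = 19.0 M⁻¹ h⁻¹)
    reagent ⇌ dormant form (K = 0.380, k = 0.0950 h⁻¹)

Oak lies 45 points below the frozen share, further than any other set-up. The main reason is the exchange between starting material and other conformer: taken away, oak gives 61.1% instead of 21.8%. The neighbour of cedar charged with 1.2 M of reagent, 6.00 equiv to starting material, has the same frozen share, 66.7%, and I expect it closer beneath that than cedar. It gives 63.8%, a leak of 2.9 points against 15 points in cedar.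

All runs come from a simulation with constants of no real substance, noise included.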